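## The problem

Compound 20 is a cyclohexane with three stereocentres: the tertiary carbinol C1 (R), the secondary chloride C3 (S) and the methyl-bearing tertiary bromide C4 (S). C1 carries a chain in which C7 is a 1,1-disubstituted alkene carbon (C7=C14H2), C8 is a methylene and C9 (S) is an allylic carbinol next to the C10=C11 trisubstituted alkene. On the ring the C1 hydroxyl is cis to bromine and trans to chlorine, and the halogens are trans to each other. C1 can therefore control C3 and C4 if its oxygen is made to bridge to C4, whereas C9 is insulated from the ring by C7 and C8 and must be set by a reagent. The halogen pattern (chlorine on the less substituted carbon, bromine on the tertiary one) is the reverse of what an interhalogen adds to a C3=C4(CH3) alkene, so electrophilic chlorine and nucleophilic bromide have to arrive in separate operations. The tertiary bromide beside a chloride will not tolerate strong base, Lewis acid or prolonged heat, the C9 alcohol ionises easily in acid, and once C7 is sp2 the C1 carbinol is allylic too; this dictates much of the order of events. C1 is a quaternary carbinol whose two ring arms (C2, C6) differ only at remote atoms, so a face-selective carbonyl addition is unattractive. Without its halogens the ring is a 4-methylcyclohex-3-en-1-ol with C1 homoallylic to C3=C4(CH3), which is the array a 2-methylbicyclo[3.1.0]hex-2-yl cation releases when its shared cyclopropane bond opens, so C1 can be traced back to a cyclopropane stereocentre.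

## Retrosynthesis

**C7=C14 (20 ⇒ 19 ⇒ 18).** The methylene is removed first, giving ketone 18 by way of the β-hydroxysilane 19. It has to be the last bond made, because a C7 alkene would make the C1–O bond allylic and unfit for the cationic halogen chemistry. A Peterson sequence is preferred to ylide or titanium reagents: the addition uses a weakly basic organocerium reagent and the elimination is acid-induced, so the tertiary bromide never meets a strong base, and the same acid removes the silyl ether on C1.

**C8–C9 (18 ⇒ 16 + 17).** An aldol cut removes five carbons and the C9 stereocentre, leaving methyl ketone 16 and 3-methylbut-2-enal 17. The alternative, a 2-substituted allyl metal adding to 17, would require making an allyl metal in the presence of the tertiary bromide. The aldol uses the acetyl group that the halogen chemistry needs anyway. The forward reaction must be reagent-controlled at C9 and must enolise with an amine base at low temperature.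

**C4–Br, then C3–Cl and C4–O (16 ⇒ 15 ⇒ 14).** The bromide is traced to the bridged ether 15 (C1–O–C4), and 15 to the hydroxy alkene 14 by chloroetherification. This detour solves the regiochemistry: the chloronium ion is captured by the C1 hydroxyl instead of bromide, stored as an ether, and released to bromide later. It also solves the stereochemistry, since only the chloronium ion anti to the C1 oxygen can cyclise (Cl trans to OH), and re-opening anti to chlorine places bromine on the oxygen's face. The acetyl group on C1 is essential. It leaves the tertiary hydroxyl as the only nucleophile; in diols 11 or 13 the side-chain hydroxyl would close a 2-oxabicyclo[2.2.2]octane from the other face and set C3 wrongly. It also blocks ionisation of the C1–O bond during the opening.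

**Acetyl from CH2OPMB (14 ⇒ 13 ⇒ 12 ⇒ 11 ⇒ 10).** Oxidation-level changes and one methyl addition connect 14 to the ring-expansion product 10. The acetyl group cannot be carried through the key step, because a carbonyl on C1 would forbid the positive charge that must develop there; an sp3, oxygenated C7 is the right spectator.

**Key disconnection (10 ⇒ 9).** Re-forming the C1–C3 bond and moving the hydroxyl from C1 to C4 turns cyclohexenol 10 into the bicyclo[3.1.0]hexanol 9. The quaternary carbinol becomes a cyclopropane stereocentre. The forward reaction must open the shared cyclopropane bond with water entering at C1 anti to the departing C3.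

**Cyclopropane (9 ⇒ 8 ⇒ 7).** Methyl addition gives 9 from ketone 8, and 8 comes from diazoketone 7 by intramolecular carbene addition to a 1,1-disubstituted alkene. Cis fusion is enforced, so one catalyst-controlled facial decision sets both cyclopropane centres.

**Chain (7 ⇒ 6 ⇒ 5 ⇒ 3 + 4 ⇒ 1 + 2).** Diazo transfer via the activated diketone 6 leads to methyl ketone 5. A Claisen rearrangement of the isopropenyl ether of allylic alcohol 3 with 2-methoxypropene 4 makes the C–C bond. 3 is the mono-PMB ether of diol 1, made with chloride 2.

## Roads not taken

**Alternative 1: halogen interchange.** The cut traces the C4–Br/C3–Cl pair to its constitutional isomer, (1R,3R,4R)-1-acetyl-3-bromo-4-chloro-4-methylcyclohexyl benzoate A2, the normal product of bromonium formation and chloride capture. In the forward key step, heating A2 exchanges the two antiperiplanar halogens in one step, each with inversion, to give 1-acetyl-4-bromo-3-chloro-4-methylcyclohexyl benzoate A1.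
- Merits: it uses the regiochemistry electrophilic bromine gives naturally, one reagent brings in both halogens, the trans relationship is guaranteed, and no bridged intermediate is needed.
- Weak points: each halogen stays on its own face during the shift, so A2 needs bromine syn to the C1 oxygen, and an ester on C1 has no tether to enforce that. The interchange is an equilibrium between two trans-diaxial dihalides of similar energy, reached by heating a tertiary halide. The step does nothing for C1.
- Comparison: this road is equal in length at the halogen stage and better in atom economy. The chosen plan sets against it face control through a covalent C1–O–C4 bridge and a kinetically controlled opening, although its step 12 carries a related uncertainty at C4.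

**Alternative 2: chloro-dienophile Diels–Alder.** The cut is C2–C3 and C4–C5. In the forward key step 2-(acetoxymethyl)buta-1,3-diene A4 and (E)-3-chloro-2-methylprop-2-enal A5 combine under a triflimide-activated oxazaborolidine from (R)-diphenylprolinol to give (5-chloro-4-formyl-4-methylcyclohex-1-en-1-yl)methyl acetate A3 with Cl and CH3 cis.
- Merits: the ring, the C–Cl centre and the quaternary C4 come from one catalytic step, which reaches a chlorinated ring far sooner than the chosen plan.
- Weak points: in A3 C4 bears a formyl group where bromine must stand. Replacing it passes through a radical or cation at C4, which erases the centre the cycloaddition set. The C1 carbinol must later be installed face-selectively on the ring alkene with only remote guidance. The β-chloro enal is a sluggish dienophile and its adduct can lose HCl.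
- Comparison: this road is better on speed to a chlorinated ring, but two of the three ring centres stay unsolved. The chosen plan sets C1 first and relays it to both halogen centres.

**Alternative 3: isoprene Diels–Alder.** The cut is C1–C2 and C5–C6. In the forward key step isoprene A7 and 2-(benzoyloxy)acrolein A8 react under the bis(triflimide) salt of a chiral 1,1'-binaphthyl-2,2'-diamine to give (R)-1-formyl-4-methylcyclohex-3-en-1-yl benzoate A6.
- Merits: ring and C1 are made in one step from commodity chemicals. A6 is two or three operations from 14, which the chosen route reaches only in ten steps, and the later chemistry would be the same. In step economy this road is clearly better.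
- Weak points: enantioselectivity and para regiochemistry rest on a single catalytic step with an unactivated acyclic diene, and the benzoate must be removed next to a carbonyl group.
- Comparison: the chosen plan can only set against it a fixed constitution (no regioisomer) and a C1 configuration that is read from a cyclopropane centre and can be secured by a second carbene manifold (see fallback for step 4) before it is transcribed.

Key step: step 6

## Route

Remark: ring and chain atoms are numbered as in the target throughout (C1 carbinol, C3 chloride, C4 bromide, C7 to C11 and C14 in the chain), also for the bicyclic precursors; metal alkoxides and enolates that exist only in solution (for example the boron enolate of step 13) are treated as reactive intermediates and carry no number.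

Step 1
Reactants: 1 2-methylenepropane-1,3-diol; 2 4-methoxybenzyl chloride
Product: 3 2-{[(4-methoxybenzyl)oxy]methyl}prop-2-en-1-ol
Conditions: NaH (1 equiv), 1 in excess, Bu4NI (cat.), THF–DMF, 0 °C → rt
Reagents that add atoms: none
Why: Williamson etherification; the symmetric diol is used in excess so that the monosodium alkoxide gives mainly the mono-ether, and unreacted diol is washed out with water.

Step 2
Reactants: 3 2-{[(4-methoxybenzyl)oxy]methyl}prop-2-en-1-ol; 4 2-methoxypropene
Product: 5 5-{[(4-methoxybenzyl)oxy]methyl}hex-5-en-2-one
Conditions: 4 (excess), pyridinium p-toluenesulfonate (cat.), toluene, sealed tube, 130 °C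
Reagents that add atoms: none
Why: Saucy–Marbet (ketal) Claisen rearrangement: acid-catalysed exchange gives the allyl isopropenyl ether, whose [3,3]-shift forms the C–C bond and the methyl ketone in one operation; the mild acid leaves the PMB ether intact.

Step 3
Reactants: 5 5-{[(4-methoxybenzyl)oxy]methyl}hex-5-en-2-one
Product: 7 1-diazo-5-{[(4-methoxybenzyl)oxy]methyl}hex-5-en-2-one, via trifluoroacetyl diketone 6 (not isolated)
Conditions: LiN(SiMe3)2, THF, −78 °C; CF3CO2CH2CF3; extractive work-up, crude 6 used at once; MsN3, Et3N, H2O, MeCN, rt
Reagents that add atoms: methanesulfonyl azide, CS(=O)(=O)N=[N+]=[N-] (the two diazo nitrogens); 2,2,2-trifluoroethyl trifluoroacetate, O=C(OCC(F)(F)F)C(F)(F)F (trifluoroacetyl group of 6 only, lost again on diazo transfer)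
Why: Detrifluoroacetylative diazo transfer: the kinetic enolate forms at the methyl group, trifluoroacetylation activates that carbon, and the sulfonyl azide transfers N2 with loss of the trifluoroacetyl group; no diazomethane is needed.

Step 4
Reactants: 7 1-diazo-5-{[(4-methoxybenzyl)oxy]methyl}hex-5-en-2-one
Product: 8 (1R,5R)-5-{[(4-methoxybenzyl)oxy]methyl}bicyclo[3.1.0]hexan-2-one
Conditions: (CuOTf)2·C6H6 (2.5 mol %), 2,2'-(propane-2,2-diyl)bis(4-tert-butyl-4,5-dihydrooxazole) (6 mol %, the antipode giving (1R,5R)-8), CH2Cl2, slow addition of 7, rt
Reagents that add atoms: none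
Why: Intramolecular cyclopropanation of an alkenyl diazoketone by a copper carbene; cis fusion is geometrically enforced, so the C2-symmetric bis(oxazoline) makes a single facial choice at the 1,1-disubstituted alkene that fixes both cyclopropane centres; five-ring formation is faster than attack on the remote ether oxygen or arene.

Step 5
Reactants: 8 (1R,5R)-5-{[(4-methoxybenzyl)oxy]methyl}bicyclo[3.1.0]hexan-2-one
Product: 9 (1R,2S,5R)-5-{[(4-methoxybenzyl)oxy]methyl}-2-methylbicyclo[3.1.0]hexan-2-ol
Conditions: MeMgBr, THF, −78 → 0 °C; aq. NH4Cl
Reagents that add atoms: methylmagnesium bromide, C[Mg]Br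
Why: Grignard addition from the convex face, anti to the cyclopropane methylene, should give the 2S carbinol; the selectivity is not critical because this carbon becomes sp2 in step 6.

Step 6
Reactants: 9 (1R,2S,5R)-5-{[(4-methoxybenzyl)oxy]methyl}-2-methylbicyclo[3.1.0]hexan-2-ol
Product: 10 (1R)-1-{[(4-methoxybenzyl)oxy]methyl}-4-methylcyclohex-3-en-1-ol
Conditions: H2SO4 (0.05 M), THF–H2O (1:1), 0 °C → rt, quench with NaHCO3 at full conversion
Reagents that add atoms: water, O
Why: Protonation and loss of the tertiary hydroxyl at C4 gives a cyclopropylcarbinyl cation delocalised into the cyclopropane; water then attacks the quaternary cyclopropane carbon C1 anti to C3 as the C1–C3 bond becomes the C3=C4 π bond. The closest known reaction type is the acid-mediated cyclopropylcarbinyl-to-homoallyl ring expansion of sabinene hydrate to terpinen-4-ol (thujane to p-menthane). The six-membered ring is not closed by a cyclisation: it arises when the bond shared by the three- and five-membered rings breaks, merging them. The new stereocentre C1 is controlled by the configuration of the cyclopropane carbon set in step 4, which is transcribed with inversion and gives R. Cleavage of the shared bond rather than the external C2–C3 bond is required, and is secured because only the former leads to a tertiary cationic terminus and releases the strain of both rings. Capture by water rather than proton loss is favoured by the dilute, water-rich medium and low temperature. Fidelity at C1 requires bond making to accompany bond breaking; the inductively withdrawing CH2OPMB group on C1 disfavours a free, achiral cyclohex-3-enyl cation. The PMB ether tolerates the dilute acid, and the reaction is stopped before the product alkene can be protonated.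

Step 7
Reactants: 10 (1R)-1-{[(4-methoxybenzyl)oxy]methyl}-4-methylcyclohex-3-en-1-ol
Product: 11 (1R)-1-(hydroxymethyl)-4-methylcyclohex-3-en-1-ol
Conditions: DDQ, CH2Cl2–pH 7 buffer (10:1), 0 °C → rt
Reagents that add atoms: none
Why: Oxidative PMB cleavage; the wet, buffered medium hydrolyses the benzylic oxocarbenium ion before the neighbouring tertiary hydroxyl can trap it as an acetal, and neutrality protects the acid-sensitive ene-diol.

Step 8
Reactants: 11 (1R)-1-(hydroxymethyl)-4-methylcyclohex-3-en-1-ol
Product: 12 (1R)-1-hydroxy-4-methylcyclohex-3-ene-1-carbaldehyde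
Conditions: SO3·pyridine, DMSO, i-Pr2NEt, CH2Cl2, 0 °C; used crude
Reagents that add atoms: none
Why: Parikh–Doering oxidation takes the primary alcohol to the aldehyde without touching the tertiary alcohol and without glycol cleavage; the aldehyde has no α-hydrogen and cannot epimerise.

Step 9
Reactants: 12 (1R)-1-hydroxy-4-methylcyclohex-3-ene-1-carbaldehyde
Product: 13 (1R)-1-(1-hydroxyethyl)-4-methylcyclohex-3-en-1-ol (both epimers at the new carbinol)
Conditions: MeMgBr (2.5 equiv), THF, −78 → 0 °C; aq. NH4Cl
Reagents that add atoms: methylmagnesium bromide, C[Mg]Br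
Why: Grignard addition to the aldehyde after deprotonation of the tertiary hydroxyl by the first equivalent; the new centre is oxidised away in step 10.

Step 10
Reactants: 13 (1R)-1-(1-hydroxyethyl)-4-methylcyclohex-3-en-1-ol
Product: 14 1-[(1R)-1-hydroxy-4-methylcyclohex-3-en-1-yl]ethan-1-one
Conditions: IBX, DMSO, rt
Reagents that add atoms: none
Why: IBX oxidises the secondary alcohol of a 1,2-diol to the α-hydroxy ketone without C–C cleavage and leaves the alkene and tertiary alcohol untouched.

Step 11
Reactants: 14 1-[(1R)-1-hydroxy-4-methylcyclohex-3-en-1-yl]ethan-1-one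
Product: 15 1-[(1S,2S,4R)-2-chloro-1-methyl-7-oxabicyclo[2.2.1]heptan-4-yl]ethan-1-one
Conditions: NCS, Ph3P=S (5 mol %), CH2Cl2, −20 °C → rt
Reagents that add atoms: N-chlorosuccinimide, O=C1CCC(=O)N1Cl
Why: Chloroetherification (electrophilic halocyclisation): the chloronium ion on the face opposite the C1 hydroxyl is opened at the tertiary carbon C4 by that hydroxyl through a boat-like transition state; anti addition places C3–Cl trans to the C1 oxygen, and only this facial isomer of the chloronium ion can cyclise.

Step 12
Reactants: 15 1-[(1S,2S,4R)-2-chloro-1-methyl-7-oxabicyclo[2.2.1]heptan-4-yl]ethan-1-one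
Product: 16 1-[(1R,3S,4S)-4-bromo-3-chloro-4-methyl-1-(trimethylsilyloxy)cyclohexyl]ethan-1-one
Conditions: Me3SiBr, 2,6-di-tert-butyl-4-methylpyridine (cat.), CH2Cl2, −40 → 0 °C
Reagents that add atoms: bromotrimethylsilane, C[Si](C)(C)Br
Why: Silyl bromide cleavage of a tertiary alkyl ether: silylation of the bridging oxygen, ionisation of the C4–O bond assisted by the antiperiplanar C3–Cl (the reverse of step 11), and capture by bromide at C4 anti to chlorine, that is on the face the oxygen leaves (net retention at C4). The acetyl group blocks ionisation at C1, the silylated oxygen cannot re-close, and the C1 oxygen emerges protected.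

Step 13
Reactants: 16 1-[(1R,3S,4S)-4-bromo-3-chloro-4-methyl-1-(trimethylsilyloxy)cyclohexyl]ethan-1-one; 17 3-methylbut-2-enal
Product: 18 (3S)-1-[(1R,3S,4S)-4-bromo-3-chloro-4-methyl-1-(trimethylsilyloxy)cyclohexyl]-3-hydroxy-5-methylhex-4-en-1-one
Conditions: (+)-Ipc2BCl, Et3N, Et2O, −78 → 0 °C; 17, −78 → −20 °C; pH 7 buffer, MeOH, 30% H2O2, 0 °C
Reagents that add atoms: none
Why: Boron aldol of a methyl ketone under reagent control: 16 can enolise only toward C8, the isopinocampheyl groups differentiate the aldehyde faces (si-face attack is expected for this enantiomer of the reagent with methyl ketone enolates, giving 9S), and boron enolates add 1,2 to enals; the amine base at low temperature spares the tertiary bromide.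

Step 14
Reactants: 18 (3S)-1-[(1R,3S,4S)-4-bromo-3-chloro-4-methyl-1-(trimethylsilyloxy)cyclohexyl]-3-hydroxy-5-methylhex-4-en-1-one
Product: 19 (4S)-2-[(1R,3S,4S)-4-bromo-3-chloro-4-methyl-1-(trimethylsilyloxy)cyclohexyl]-6-methyl-1-(trimethylsilyl)hept-5-ene-2,4-diol (both epimers at C2 of the chain)
Conditions: Me3SiCH2MgCl, CeCl3, THF, −78 → 0 °C; aq. NH4Cl
Reagents that add atoms: (trimethylsilyl)methylmagnesium chloride, C[Si](C)(C)C[Mg]Cl
Why: First stage of a Peterson olefination: the weakly basic organocerium reagent adds to the hindered, enolisable β-hydroxy ketone without retro-aldol cleavage or loss of HBr; one equivalent is consumed by the C9 hydroxyl, and the configuration of the new carbinol is irrelevant.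

Step 15
Reactants: 19 (4S)-2-[(1R,3S,4S)-4-bromo-3-chloro-4-methyl-1-(trimethylsilyloxy)cyclohexyl]-6-methyl-1-(trimethylsilyl)hept-5-ene-2,4-diol
Product: 20 (1R,3S,4S)-4-bromo-3-chloro-1-[(4S)-4-hydroxy-6-methylhepta-1,5-dien-2-yl]-4-methylcyclohexan-1-ol
Conditions: 48% aq. HF, MeCN, 0 °C; NaHCO3 quench
Reagents that add atoms: none
Why: Acid-induced Peterson elimination of the tertiary β-hydroxysilane, which can only give the C7=C14 methylene, with cleavage of the trimethylsilyl ether on C1 by the same reagent; brief exposure to cold, dilute HF should leave the allylic C9 alcohol and the tertiary bromide intact.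

## Compound list

1 | 2-methylenepropane-1,3-diol | C=C(CO)CO | starting material
2 | 4-methoxybenzyl chloride | COc1ccc(CCl)cc1 | starting material
3 | 2-{[(4-methoxybenzyl)oxy]methyl}prop-2-en-1-ol | C=C(CO)COCc1ccc(OC)cc1 | intermediate
4 | 2-methoxypropene | C=C(C)OC | starting material
5 | 5-{[(4-methoxybenzyl)oxy]methyl}hex-5-en-2-one | CC(=O)CCC(=C)COCc1ccc(OC)cc1 | intermediate
6 | 1,1,1-trifluoro-7-{[(4-methoxybenzyl)oxy]methyl}oct-7-ene-2,4-dione | COc1ccc(COCC(=C)CCC(=O)CC(=O)C(F)(F)F)cc1 | intermediate
7 | 1-diazo-5-{[(4-methoxybenzyl)oxy]methyl}hex-5-en-2-one | [N-]=[N+]=CC(=O)CCC(=C)COCc1ccc(OC)cc1 | intermediate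
8 | (1R,5R)-5-{[(4-methoxybenzyl)oxy]methyl}bicyclo[3.1.0]hexan-2-one | COc1ccc(COC[C@]23C[C@H]2C(=O)CC3)cc1 | intermediate
9 | (1R,2S,5R)-5-{[(4-methoxybenzyl)oxy]methyl}-2-methylbicyclo[3.1.0]hexan-2-ol | COc1ccc(COC[C@]23C[C@H]2[C@@](C)(O)CC3)cc1 | intermediate
10 | (1R)-1-{[(4-methoxybenzyl)oxy]methyl}-4-methylcyclohex-3-en-1-ol | COc1ccc(COC[C@@]2(O)CCC(C)=CC2)cc1 | intermediate
11 | (1R)-1-(hydroxymethyl)-4-methylcyclohex-3-en-1-ol | OC[C@@]1(O)CCC(C)=CC1 | intermediate
12 | (1R)-1-hydroxy-4-methylcyclohex-3-ene-1-carbaldehyde | O=C[C@@]1(O)CCC(C)=CC1 | intermediate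
13 | (1R)-1-(1-hydroxyethyl)-4-methylcyclohex-3-en-1-ol (both side-chain epimers) | CC(O)[C@@]1(O)CCC(C)=CC1 | intermediate
14 | 1-[(1R)-1-hydroxy-4-methylcyclohex-3-en-1-yl]ethan-1-one | CC(=O)[C@@]1(O)CCC(C)=CC1 | intermediate
15 | 1-[(1S,2S,4R)-2-chloro-1-methyl-7-oxabicyclo[2.2.1]heptan-4-yl]ethan-1-one | CC(=O)[C@]12CC[C@](C)(O1)[C@@H](Cl)C2 | intermediate
16 | 1-[(1R,3S,4S)-4-bromo-3-chloro-4-methyl-1-(trimethylsilyloxy)cyclohexyl]ethan-1-one | CC(=O)[C@@]1(O[Si](C)(C)C)CC[C@](C)(Br)[C@@H](Cl)C1 | intermediate
17 | 3-methylbut-2-enal | CC(C)=CC=O | starting material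
18 | (3S)-1-[(1R,3S,4S)-4-bromo-3-chloro-4-methyl-1-(trimethylsilyloxy)cyclohexyl]-3-hydroxy-5-methylhex-4-en-1-one | CC(C)=C[C@@H](O)CC(=O)[C@@]1(O[Si](C)(C)C)CC[C@](C)(Br)[C@@H](Cl)C1 | intermediate
19 | (4S)-2-[(1R,3S,4S)-4-bromo-3-chloro-4-methyl-1-(trimethylsilyloxy)cyclohexyl]-6-methyl-1-(trimethylsilyl)hept-5-ene-2,4-diol (both epimers at C2 of the chain) | CC(C)=C[C@@H](O)CC(O)(C[Si](C)(C)C)[C@@]1(O[Si](C)(C)C)CC[C@](C)(Br)[C@@H](Cl)C1 | intermediate
20 | (1R,3S,4S)-4-bromo-3-chloro-1-[(4S)-4-hydroxy-6-methylhepta-1,5-dien-2-yl]-4-methylcyclohexan-1-ol | C=C(C[C@H](O)C=C(C)C)[C@@]1(O)CC[C@](C)(Br)[C@@H](Cl)C1 | target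

## Step count and weak points

Total: 15 steps. Longest linear sequence: 15 steps (1 → 20); 2, 4 and 17 are commercial and enter along the way.

**Step 6 (key step).** The most likely failure is partial loss of configuration at C1, if the C1–C3 bond ionises fully before water bonds and a free, achiral cyclohexenyl cation results. Proton loss to dienes and acid-induced follow-up reactions of 10 are the accompanying risks. Fallback, from 9 back to 10: the lithium alkoxide of 9 (n-BuLi, THF, −78 °C) is acylated with 4-nitrobenzoyl chloride to give (1R,2S,5R)-5-{[(4-methoxybenzyl)oxy]methyl}-2-methylbicyclo[3.1.0]hexan-2-yl 4-nitrobenzoate F1. F1 is solvolysed in aqueous acetone buffered with 2,6-lutidine. Ionisation then needs no acid, the medium is less ionising, and 10 is never exposed to conditions that could re-ionise it.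

**Step 12.** Capture at C4 may not stay anti to chlorine if the tertiary cation outlives the chlorine bridge, giving the C4 epimer; E1 loss of a proton is the second risk. Thermodynamic equilibration cannot be relied on to correct this. Fallback, from the crude product of step 12 back to 15: the opening is run without reliance on selectivity and the epimer 1-[(1R,3S,4R)-4-bromo-3-chloro-4-methyl-1-(trimethylsilyloxy)cyclohexyl]ethan-1-one F2 is separated by chromatography. F2 is treated with AgOTf and 2,6-di-tert-butylpyridine in CH2Cl2. In F2 the silyloxy oxygen lies anti to the C4–Br bond, so silver-assisted ionisation re-closes the bridge with loss of the silyl group. The recovered 15 is resubmitted, making the sequence iterative instead of selective.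

**Step 4.** Enantioselectivity of carbene transfer from simple diazoketones to 1,1-disubstituted alkenes is often incomplete, and the sense of induction has to be established by correlation at 8 (both antipodes of the ligand are equally available). Fallback, from 3 back to 8:
- Johnson–Claisen rearrangement of 3 with triethyl orthoacetate (EtCO2H cat., 140 °C) gives ethyl 4-{[(4-methoxybenzyl)oxy]methyl}pent-4-enoate F3.
- Condensation with lithiated mesityl methyl sulfone gives 1-(mesitylsulfonyl)-5-{[(4-methoxybenzyl)oxy]methyl}hex-5-en-2-one F4.
- Diazo transfer (4-acetamidobenzenesulfonyl azide, Et3N) gives 1-diazo-1-(mesitylsulfonyl)-5-{[(4-methoxybenzyl)oxy]methyl}hex-5-en-2-one F5.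
- CuOTf/bis(oxazoline) cyclopropanation, for which α-diazo-β-keto sulfones are a well-behaved, highly enantioselective substrate class, gives (1S,5S)-1-(mesitylsulfonyl)-5-{[(4-methoxybenzyl)oxy]methyl}bicyclo[3.1.0]hexan-2-one F6. It has the same cyclopropane sense as 8; the descriptors change because sulfur outranks oxygen.
- Reductive desulfonylation (SmI2, THF–MeOH, −78 °C) gives 8.

**Step 11.** Proton loss from the chloronium ion (ene-type allylic chlorination of the trisubstituted alkene) may outrun the boat-like closure by a hydroxyl that the neighbouring ketone makes less nucleophilic. Fallback, from 14 back to 15: intramolecular oxymercuration (Hg(O2CCF3)2, CH2Cl2; then aqueous NaCl), which is reversible and cannot end in an allylic product, gives 1-[(1S,2S,4R)-2-(chloromercurio)-1-methyl-7-oxabicyclo[2.2.1]heptan-4-yl]ethan-1-one F7 with the same anti relationship. Electrophilic cleavage of the C–Hg bond with Cl2 in pyridine at low temperature, which proceeds with retention, then gives 15.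

**Step 13.** Induction at C9 rests on the boron ligands alone, because C1 has two near-identical ring arms and offers no substrate bias. A modest diastereomer ratio, or the opposite sense (then the antipodal reagent), is the likely shortfall. Fallback, from 20 obtained as a mixture with its C9 epimer back to 20: the mixture containing (1R,3S,4S)-4-bromo-3-chloro-1-[(4R)-4-hydroxy-6-methylhepta-1,5-dien-2-yl]-4-methylcyclohexan-1-ol F8 is oxidised at the allylic alcohol with MnO2 (CH2Cl2, rt) to 2-[(1R,3S,4S)-4-bromo-3-chloro-1-hydroxy-4-methylcyclohexyl]-6-methylhepta-1,5-dien-4-one F9. Corey–Bakshi–Shibata reduction ((R)-2-methyl-CBS-oxazaborolidine, catecholborane, toluene, −78 °C) then sets C9 as S, with the alkenyl group acting as the large substituent.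

## Further compounds

F1 | step 6 | (1R,2S,5R)-5-{[(4-methoxybenzyl)oxy]methyl}-2-methylbicyclo[3.1.0]hexan-2-yl 4-nitrobenzoate | COc1ccc(COC[C@]23C[C@H]2[C@@](C)(OC(=O)c4ccc([N+](=O)[O-])cc4)CC3)cc1
F2 | step 12 | 1-[(1R,3S,4R)-4-bromo-3-chloro-4-methyl-1-(trimethylsilyloxy)cyclohexyl]ethan-1-one | CC(=O)[C@@]1(O[Si](C)(C)C)CC[C@@](C)(Br)[C@@H](Cl)C1
F3 | step 4 | ethyl 4-{[(4-methoxybenzyl)oxy]methyl}pent-4-enoate | CCOC(=O)CCC(=C)COCc1ccc(OC)cc1
F4 | step 4 | 1-(mesitylsulfonyl)-5-{[(4-methoxybenzyl)oxy]methyl}hex-5-en-2-one | COc1ccc(COCC(=C)CCC(=O)CS(=O)(=O)c2c(C)cc(C)cc2C)cc1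
F5 | step 4 | 1-diazo-1-(mesitylsulfonyl)-5-{[(4-methoxybenzyl)oxy]methyl}hex-5-en-2-one | COc1ccc(COCC(=C)CCC(=O)C(=[N+]=[N-])S(=O)(=O)c2c(C)cc(C)cc2C)cc1
F6 | step 4 | (1S,5S)-1-(mesitylsulfonyl)-5-{[(4-methoxybenzyl)oxy]methyl}bicyclo[3.1.0]hexan-2-one | COc1ccc(COC[C@]23C[C@@]2(S(=O)(=O)c4c(C)cc(C)cc4C)C(=O)CC3)cc1
F7 | step 11 | 1-[(1S,2S,4R)-2-(chloromercurio)-1-methyl-7-oxabicyclo[2.2.1]heptan-4-yl]ethan-1-one | CC(=O)[C@]12CC[C@](C)(O1)[C@@H]([Hg]Cl)C2
F8 | step 13 | (1R,3S,4S)-4-bromo-3-chloro-1-[(4R)-4-hydroxy-6-methylhepta-1,5-dien-2-yl]-4-methylcyclohexan-1-ol | C=C(C[C@@H](O)C=C(C)C)[C@@]1(O)CC[C@](C)(Br)[C@@H](Cl)C1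
F9 | step 13 | 2-[(1R,3S,4S)-4-bromo-3-chloro-1-hydroxy-4-methylcyclohexyl]-6-methylhepta-1,5-dien-4-one | C=C(CC(=O)C=C(C)C)[C@@]1(O)CC[C@](C)(Br)[C@@H](Cl)C1
A1 | alternative 1 | (1R,3S,4S)-1-acetyl-4-bromo-3-chloro-4-methylcyclohexyl benzoate | CC(=O)[C@@]1(OC(=O)c2ccccc2)CC[C@](C)(Br)[C@@H](Cl)C1
A2 | alternative 1 | (1R,3R,4R)-1-acetyl-3-bromo-4-chloro-4-methylcyclohexyl benzoate | CC(=O)[C@@]1(OC(=O)c2ccccc2)CC[C@@](C)(Cl)[C@H](Br)C1
A3 | alternative 2 | (5-chloro-4-formyl-4-methylcyclohex-1-en-1-yl)methyl acetate (Cl cis to CH3) | CC(=O)OCC1=CC[C@](C)(C=O)[C@@H](Cl)C1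
A4 | alternative 2 | 2-(acetoxymethyl)buta-1,3-diene | C=CC(=C)COC(C)=O
A5 | alternative 2 | (E)-3-chloro-2-methylprop-2-enal | Cl/C=C(\C)C=O
A6 | alternative 3 | (R)-1-formyl-4-methylcyclohex-3-en-1-yl benzoate | O=C[C@@]1(OC(=O)c2ccccc2)CCC(C)=CC1
A7 | alternative 3 | isoprene | C=CC(C)=C
A8 | alternative 3 | 2-(benzoyloxy)acrolein | C=C(C=O)OC(=O)c1ccccc1
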